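**Retrosynthetic overview**
1. Granosolide B (22) comes from double acetylation of the 3,11-diol 21.
2. 21 comes from the open-chain epoxy aldehyde/vinyl bromide 18 in one flask. A Ni/Cr coupling closes C7–C8, and the new C7 alkoxide opens the (3S,4S)-epoxide at C4. The 14-membered carbocycle and the tetrahydrofuran form together.
3. 18 is built by growing C4–C7 on C3 of lactone 13: Luche reduction, Johnson–Claisen rearrangement, ent-Shi epoxidation, i-Bu2AlH.
4. The α-methylene-ε-lactone 13 comes from lactonisation of 12. 12 comes from Baeyer–Villiger lactone 10 (C12–O set with retention), made after oxidising the isopropenyl group to an acrylic acid.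
5. Ketone 7 comes from a reductive aldol of (R)-carvone with 4-bromopent-4-enal, in which C1 controls C12 and C11. Ring order: ε-lactone first, then carbocycle and tetrahydrofuran in the same operation.

Numbering (cembrane):
- C1 is the CH bearing C15. C15 carries =C17H2 and C16 (the lactone C=O).
- C3 and C11 are the acetoxy carbons.
- C4 and C7 are the tetrahydrofuran carbons.
- C8 carries =CH2.
- C12 is the quaternary carbon bearing the lactone oxygen.

Assumption: the (R)-sulfonamide ligand of step 12 directs Re-face attack on the C7 aldehyde (giving 7S); if the sense proved opposite, its antipode would be used.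

**Step 1**
Reactants: 1 2-bromoprop-2-en-1-ol
Product: 3 4-bromopent-4-enal, via 2-bromoallyl vinyl ether 2 (not isolated)
Conditions: Pd(OAc)2 (0.5 mol %), 1,10-phenanthroline, triethylene glycol divinyl ether, 85 °C, then 150 °C, distil
Reagents that add atoms: triethylene glycol divinyl ether, C=COCCOCCOCCOC=C
Why: Transfer vinylation followed by thermal Claisen rearrangement of the allyl vinyl ether is a standard route to γ,δ-unsaturated aldehydes, leaves the vinyl bromide untouched and creates no stereocenter.

**Step 2**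
Reactants: 4 (R)-(−)-carvone; 3 4-bromopent-4-enal
Product: 7 (2R,5R)-2-[(1R)-4-bromo-1-(triethylsilyloxy)pent-4-en-1-yl]-2-methyl-5-(prop-1-en-2-yl)cyclohexan-1-one, via lithium enolate 5 (not isolated), via lithium aldolate 6 (not isolated)
Conditions: LiBH(s-Bu)3 (1.0 equiv), THF, −78 °C; 3, −78 °C; Et3SiOTf, −78 to 0 °C
Reagents that add atoms: triethylsilyl trifluoromethanesulfonate, CC[Si](CC)(CC)OS(=O)(=O)C(F)(F)F
Why: Reductive aldol: 1,4-hydride addition gives the regiodefined tetrasubstituted enolate, chair-like axial attack on the face cis to the equatorial isopropenyl group (the sense seen in Robinson annulations of dihydrocarvone) sets 12R, a closed Zimmerman–Traxler transition state sets 11R, and silylation of the aldolate blocks retro-aldol.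

**Step 3**
Reactants: 7 silyl ether ketone
Product: 8 allylic alcohol (7 with the isopropenyl CH3 turned into C16H2OH; 1R,11R,12R)
Conditions: SeO2 (0.3 equiv), t-BuOOH, CH2Cl2, 0 to 25 °C
Reagents that add atoms: tert-butyl hydroperoxide, CC(C)(C)OO
Why: Catalytic SeO2 allylic oxidation (ene reaction, then [2,3]-shift) attacks the only electron-rich alkene at its methyl group, the bromoalkene is deactivated, and any over-oxidised enal converges in step 4.

**Step 4**
Reactants: 8 allylic alcohol
Product: 9 keto acid (C16 = CO2H; 2-substituted acrylic acid on C1; 1R,11R,12R)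
Conditions: TEMPO (cat.), NaOCl (cat.), NaClO2, MeCN–phosphate buffer pH 6.7, 35 °C
Reagents that add atoms: sodium chlorite, [Na+].[O-]Cl=O
Why: TEMPO/chlorite oxidation takes the primary allylic alcohol through the enal to the acid under near-neutral conditions that spare the ketone, silyl ether and vinyl bromide.

**Step 5**
Reactants: 9 keto acid
Product: 10 seven-membered lactone acid (O inserted between C3 and C12; 1R,11R,12R)
Conditions: m-CPBA (2.5 equiv), CH2Cl2, 25 to 40 °C
Reagents that add atoms: m-CPBA, OOC(=O)c1cccc(Cl)c1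
Why: Baeyer–Villiger oxidation: the fully substituted C12 migrates in preference to C2H2 with retention of configuration, turning the C12–C3 bond into the C12–O bond of the target, and the remaining alkenes (acrylic acid, vinyl bromide) are too electron-poor to be epoxidised.

**Step 6**
Reactants: 10 lactone acid
Product: 12 hydroxy acid enone (C3 isopropenyl ketone, free tertiary 12-OH, C16 acid), via Weinreb amide 11 (not isolated)
Conditions: MeNH(OMe)·HCl (1.5 equiv), CH2=C(CH3)MgBr (7 equiv), THF, −20 to 0 °C; cold aq. HCl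
Reagents that add atoms: isopropenylmagnesium bromide, C=C(C)[Mg]Br
Why: Ketone synthesis through a Weinreb amide made in situ: the magnesium amide opens the strained lactone, the chelated adduct of 11 accepts only one isopropenyl group, the magnesium carboxylate shields C16, and no stereocenter is touched.

**Step 7**
Reactants: 12 hydroxy acid enone
Product: 13 α-methylene-ε-lactone enone (C16–O–C12 lactone; C1 carries CH2C(=O)C(CH3)=CH2)
Conditions: 2-methyl-6-nitrobenzoic anhydride, DMAP, Et3N, toluene (5 mM), 25 to 60 °C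
Reagents that add atoms: none
Why: Shiina lactonisation (mixed anhydride and DMAP acyl transfer): the tertiary 12-OH is the only free hydroxyl, closure of the seven-membered ring is helped by the quaternary C12, and no bond at C12 is broken, so its configuration is kept.

**Step 8**
Reactants: 13 lactone enone
Product: 14 allylic alcohol (C3 carbinol, both epimers)
Conditions: NaBH4, CeCl3·7H2O, MeOH, −78 °C
Reagents that add atoms: none
Why: Luche reduction gives clean 1,2-addition to the enone at a temperature where the hindered α-methylene lactone is inert, and the C3 epimer mixture does not matter because C3 becomes sp2 in step 9.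

**Step 9**
Reactants: 14 allylic alcohol
Product: 16 ethyl (E)-ester (C3=C4 trisubstituted E-alkene, C7 = CO2Et), via ketene acetal 15 (not isolated)
Conditions: CH3C(OEt)3, EtCO2H (cat.), BHT, 135 °C
Reagents that add atoms: triethyl orthoacetate, CC(OCC)(OCC)OCC
Why: Johnson–Claisen rearrangement through a chair transition state with the C2 chain equatorial gives the E-alkene (typically >95:5), adds C6–C7, and consumes the 3-OH before it can attack the lactone.

**Step 10**
Reactants: 16 (E)-ester
Product: 17 (3S,4S)-epoxy ester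
Conditions: ent-Shi ketone (L-series, from L-sorbose, 30 mol %), 2KHSO5·KHSO4·K2SO4, K2CO3, Bu4NHSO4, MeCN–(MeO)2CH2–aq. Na2B4O7 buffer, 0 °C
Reagents that add atoms: potassium peroxymonosulfate, [K+].[O-]S(=O)(=O)OO
Why: Shi asymmetric epoxidation: the chiral dioxirane reacts only with the electron-rich trisubstituted alkene, and because the D-fructose ketone gives R,R-epoxides on such E-alkenes, its enantiomer sets 3S,4S under catalyst control.

**Step 11**
Reactants: 17 epoxy ester
Product: 18 epoxy aldehyde (C7 = CHO)
Conditions: i-Bu2AlH (1.05 equiv), CH2Cl2, −78 °C; MeOH, aq. potassium sodium tartrate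
Reagents that add atoms: none
Why: Partial ester reduction: the unhindered ethyl ester forms a stable aluminium hemiacetal at −78 °C, while the conjugated lactone of a tertiary alcohol reacts far more slowly (like a tert-butyl ester), and the epoxide and silyl ether are inert.

**Step 12**
Reactants: 18 epoxy aldehyde
Product: 21 tricyclic 3,11-diol (1R,3S,4R,7S,11R,12R), via macrocyclic epoxy alcohol 19 (not isolated), via tetrahydrofuran silyl ether 20 (not isolated)
Conditions: CrCl2 (8 equiv), (R)-N-[2-(4-isopropyl-4,5-dihydrooxazol-2-yl)-6-methylphenyl]methanesulfonamide (8.8 equiv), Et3N (8.8 equiv), NiCl2(2,9-dimethyl-1,10-phenanthroline) (10 mol %), THF, 18 added over 12 h (2 mM), 25 °C; then H2O, camphorsulfonic acid to pH 2, 25 °C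
Reagents that add atoms: none
Why: Proposed new method: zerovalent nickel inserts into C8–Br, the vinyl group passes to trivalent chromium and adds under ligand control to the Re face of the C7 aldehyde (closing the 14-membered ring and setting 7S), the resulting γ,δ-epoxy alkoxide (the alcohol after acidification) then opens the activated trisubstituted epoxide at tertiary C4 in a 5-exo mode with inversion (4S to 4R) to give the cis-tetrahydrofuran and the free 3S carbinol while the acid also removes the silyl group, the closest known reaction types being Nozaki–Hiyama–Kishi macrocyclisation and the Nozaki–Hiyama–Kishi coupling/Williamson etherification sequence.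

**Step 13**
Reactants: 21 tricyclic diol
Product: 22 Granosolide B
Conditions: Ac2O, pyridine, DMAP (cat.), CH2Cl2, 0 to 25 °C
Reagents that add atoms: acetic anhydride, CC(=O)OC(C)=O
Why: Ordinary DMAP-catalysed O-acylation caps both secondary alcohols (C3, C11) without breaking any bond at a stereocenter, and fast acetylation of 3-OH pre-empts its attack on the lactone.

**Compound list**
1 | 2-bromoprop-2-en-1-ol | OCC(Br)=C | starting material
2 | 2-bromoallyl vinyl ether | C=COCC(Br)=C | intermediate
3 | 4-bromopent-4-enal | O=CCCC(Br)=C | intermediate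
4 | (R)-(−)-carvone | C=C(C)[C@@H]1CC=C(C)C(=O)C1 | starting material
5 | lithium enolate of (R)-dihydrocarvone (C3=C12) | C=C(C)[C@@H]1CCC(C)=C([O-])C1.[Li+] | intermediate
6 | lithium aldolate (1R,11R,12R) | C=C(C)[C@@H]1CC[C@](C)([C@H]([O-])CCC(Br)=C)C(=O)C1.[Li+] | intermediate
7 | (2R,5R)-2-[(1R)-4-bromo-1-(triethylsilyloxy)pent-4-en-1-yl]-2-methyl-5-(prop-1-en-2-yl)cyclohexan-1-one | C=C(C)[C@@H]1CC[C@](C)([C@H](O[Si](CC)(CC)CC)CCC(Br)=C)C(=O)C1 | intermediate
8 | allylic alcohol (C16H2OH) | C=C(CO)[C@@H]1CC[C@](C)([C@H](O[Si](CC)(CC)CC)CCC(Br)=C)C(=O)C1 | intermediate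
9 | keto acid (C16 CO2H) | C=C(C(=O)O)[C@@H]1CC[C@](C)([C@H](O[Si](CC)(CC)CC)CCC(Br)=C)C(=O)C1 | intermediate
10 | Baeyer–Villiger lactone acid (C3(=O)–O–C12) | C=C(C(=O)O)[C@@H]1CC[C@](C)([C@H](O[Si](CC)(CC)CC)CCC(Br)=C)OC(=O)C1 | intermediate
11 | C3 Weinreb amide hydroxy acid | C=C(C(=O)O)[C@@H](CC(=O)N(C)OC)CC[C@@](C)(O)[C@H](O[Si](CC)(CC)CC)CCC(Br)=C | intermediate
12 | hydroxy acid enone | C=C(C(=O)O)[C@@H](CC(=O)C(C)=C)CC[C@@](C)(O)[C@H](O[Si](CC)(CC)CC)CCC(Br)=C | intermediate
13 | α-methylene-ε-lactone enone | C=C1C(=O)O[C@@](C)([C@H](O[Si](CC)(CC)CC)CCC(Br)=C)CC[C@@H]1CC(=O)C(C)=C | intermediate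
14 | lactone allylic alcohol (C3 epimers) | C=C1C(=O)O[C@@](C)([C@H](O[Si](CC)(CC)CC)CCC(Br)=C)CC[C@@H]1CC(O)C(C)=C | intermediate
15 | C3–O ketene ethyl acetal | C=C1C(=O)O[C@@](C)([C@H](O[Si](CC)(CC)CC)CCC(Br)=C)CC[C@@H]1CC(OC(=C)OCC)C(C)=C | intermediate
16 | lactone (E)-alkene ethyl ester | C=C1C(=O)O[C@@](C)([C@H](O[Si](CC)(CC)CC)CCC(Br)=C)CC[C@@H]1C/C=C(\C)CCC(=O)OCC | intermediate
17 | (3S,4S)-epoxy ethyl ester | C=C1C(=O)O[C@@](C)([C@H](O[Si](CC)(CC)CC)CCC(Br)=C)CC[C@@H]1C[C@@H]2O[C@@]2(C)CCC(=O)OCC | intermediate
18 | (3S,4S)-epoxy aldehyde | C=C1C(=O)O[C@@](C)([C@H](O[Si](CC)(CC)CC)CCC(Br)=C)CC[C@@H]1C[C@@H]2O[C@@]2(C)CCC=O | intermediate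
19 | macrocyclic (7S)-epoxy alcohol | C=C1C(=O)O[C@]2(C)CC[C@@H]1C[C@@H]3O[C@@]3(C)CC[C@H](O)C(=C)CC[C@H]2O[Si](CC)(CC)CC | intermediate
20 | tricyclic 3-ol 11-triethylsilyl ether | C=C1C(=O)O[C@]2(C)CC[C@@H]1C[C@H](O)[C@@]1(C)CC[C@H](O1)C(=C)CC[C@H]2O[Si](CC)(CC)CC | intermediate
21 | tricyclic 3,11-diol | C=C1C(=O)O[C@]2(C)CC[C@@H]1C[C@H](O)[C@@]1(C)CC[C@H](O1)C(=C)CC[C@H]2O | intermediate
22 | Granosolide B | C=C1C(=O)O[C@]2(C)CC[C@@H]1C[C@H](OC(C)=O)[C@@]1(C)CC[C@H](O1)C(=C)CC[C@H]2OC(C)=O | target

**Step count:** 13 steps in total. The longest linear sequence is also 13 steps (1 → 3 → 7 → 22; carvone enters at step 2).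

**The three steps most likely to fail**

**Step 12 (one-pot ring closure and etherification).** The risks are a sluggish vinyl bromide, the wrong C7 face, and loss of the epoxide. The fallback builds the two rings one after the other, starting from 16.
- i-Bu2AlH gives the alkene aldehyde F6.
- Ligand-free CrCl2/NiCl2 macrocyclisation in DMSO gives the macrocyclic allylic alcohol F7 as a C7 mixture.
- Dess–Martin oxidation gives the macrocyclic enone F8.
- (R)-2-methyl-CBS-oxazaborolidine/BH3·SMe2 gives the 7S allylic alcohol F9.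
- VO(acac)2/t-BuOOH epoxidation of C3=C4, directed by the bishomoallylic 7-OH, is followed by spontaneous 5-exo opening and gives the cis-tetrahydrofuran 20.
- Acid desilylation rejoins the route at 21.

**Step 7 (acylation of a very hindered tertiary alcohol).** The fallback avoids acylating a neutral alcohol and instead uses the alkoxide released when the Baeyer–Villiger lactone is opened. It starts from 9.
- Me3SiCHN2 gives the keto methyl ester F3.
- m-CPBA gives the lactone methyl ester F4.
- MeNH(OMe)·HCl/i-PrMgCl opens the saturated lactone. The magnesium tertiary alkoxide set free closes onto the neighbouring methyl acrylate ester and gives the Weinreb amide ε-lactone F5.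
- CH2=C(CH3)MgBr at −78 °C rejoins the route at 13.

**Step 2 (diastereocontrol at C12 and C11 in the lithium aldol).** The fallback separates enolate formation from C–C bond formation. It starts from 4.
- RhCl(PPh3)3-catalysed 1,4-hydrosilylation with Et3SiH gives the triethylsilyl enol ether F1, which is isolated.
- A BF3·OEt2-mediated Mukaiyama aldol with 3 (open transition state, still axial attack on the ring) gives the free aldol F2, whose isomers can be separated.
- Et3SiOTf/2,6-lutidine rejoins the route at 7.

**Further compounds**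
F1 | step 2 | triethylsilyl enol ether of (R)-dihydrocarvone | C=C(C)[C@@H]1CCC(C)=C(O[Si](CC)(CC)CC)C1
F2 | step 2 | free aldol (1R,11R,12R) | C=C(C)[C@@H]1CC[C@](C)([C@H](O)CCC(Br)=C)C(=O)C1
F3 | step 7 | keto methyl ester | C=C(C(=O)OC)[C@@H]1CC[C@](C)([C@H](O[Si](CC)(CC)CC)CCC(Br)=C)C(=O)C1
F4 | step 7 | Baeyer–Villiger lactone methyl ester | C=C(C(=O)OC)[C@@H]1CC[C@](C)([C@H](O[Si](CC)(CC)CC)CCC(Br)=C)OC(=O)C1
F5 | step 7 | Weinreb amide ε-lactone | C=C1C(=O)O[C@@](C)([C@H](O[Si](CC)(CC)CC)CCC(Br)=C)CC[C@@H]1CC(=O)N(C)OC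
F6 | step 12 | alkene aldehyde | C=C1C(=O)O[C@@](C)([C@H](O[Si](CC)(CC)CC)CCC(Br)=C)CC[C@@H]1C/C=C(\C)CCC=O
F7 | step 12 | macrocyclic allylic alcohol (C7 epimers) | C=C1C(=O)O[C@]2(C)CC[C@@H]1C/C=C(\C)CCC(O)C(=C)CC[C@H]2O[Si](CC)(CC)CC
F8 | step 12 | macrocyclic enone | C=C1C(=O)O[C@]2(C)CC[C@@H]1C/C=C(\C)CCC(=O)C(=C)CC[C@H]2O[Si](CC)(CC)CC
F9 | step 12 | 7S macrocyclic allylic alcohol | C=C1C(=O)O[C@]2(C)CC[C@@H]1C/C=C(\C)CC[C@H](O)C(=C)CC[C@H]2O[Si](CC)(CC)CC
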